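Assumption: the stereodescriptors of the target describe the achiral, centrosymmetric (1α,2α,3β,4β) isomer, so only relative configuration has to be secured, and intermediates with undefined side-chain or cyclohexene centers are diastereomer mixtures that converge.

## Structural features

The target is a cyclobutane (ring A) in which every carbon carries one substituent: C2 and C4 bear 3,4-dimethoxyphenyl rings (rings B and B'), and C1 and C3 bear carbonyl groups that are each bound to the nitrogen of a 5,6-dihydropyridin-2(1H)-one (rings C and C'), so that two exocyclic imides result. The four stereocenters are contiguous and follow an up, up, down, down sequence round ring A, so each aryl group is cis to one acyl neighbour and trans to the other, like groups are trans across the ring, and the molecule has a centre of inversion. The constitution is head-to-tail (aryl and acyl alternate), which a solution dimerisation of a cinnamic acid derivative does not deliver reliably. The fragile parts are the N-acyl enelactams, which are acyl donors, Michael acceptors and dienophiles, and the C1–H and C3–H bonds α to the imide carbonyls, which base can epimerise. Inversion at one of these carbons would relieve no vicinal strain, because the acyl group stays cis to one aryl neighbour on either face, so the configuration is held by kinetics only. The real difficulty is therefore to obtain the cis,trans,cis arrangement with the head-to-tail pattern on a strained ring and to keep it until the imides are attached at the very end. The key step exploits the fact that the ipso carbons of rings B and B' sit on C2 and C4 exactly where two carboxyl carbons sit in cis,trans,cis-cyclobutanetetracarboxylic dianhydride: those two carbons are reduced and extended to nitrovinyl groups, and rings B and B' are grown on them by [4+2] cycloaddition, so no bond to ring A is made or broken.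

## Logic of the disconnections

**17 ⇒ 15 + 14 (as 16).** The two exocyclic imide C–N bonds of 17 are cut first, giving 15 and two equivalents of 14, which is used as its lithium salt 16. The N-acyl enelactam is the most reactive function of the molecule and would not survive reduction, nitroaldol, cycloaddition or oxidation, so it has to come last. The gain is a symmetric diacyl electrophile and a purchasable lactam. The forward step must acylate nitrogen twice, faster than any base can remove the α-hydrogen of 15 or of 17.

**15 ⇒ 13 ⇒ 12.** The C–Cl bonds of 15 go back to the acids of 13, and these to the ester C–O bonds of 12. The esters are the inert form in which the two carboxyl groups travel through the whole route. Nothing is gained in skeleton; the gain is that 12 is the direct product of arene formation. The hydrolysis must not invert C1 or C3. Since no thermodynamic bias forbids that inversion, the forward step has to be fast acyl substitution by aqueous hydroxide and not equilibration under alkoxide.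

**12 ⇒ 10 (through 11).** Each benzene ring of 12 is taken back to the nitrocyclohexene ring of 10 by formally adding H2 and HNO2. This turns an aryl–cyclobutane linkage, which would be hard to make with control, into the retron of a cycloaddition. Base alone cannot be relied on for the elimination, because the nitro group of 10 is deprotonated at its own carbon and has no activated β-hydrogen. The forward step therefore first removes one H2 per ring to reach 11, in which the nitro group is allylic and its loss completes the arene without retaining nitrogen.

**10 ⇒ 8 + 9.** In each cyclohexene ring of 10 the two bonds from the ring-A-bearing carbon and the nitro-bearing carbon to their CH2 neighbours are cut, four C–C bonds in all. Two rings and twelve carbons are removed at once, leaving 8 and two equivalents of 9. The forward step must be a thermal, neutral [4+2] cycloaddition that prefers the carbon diene of 9 to any hetero-cycloaddition and leaves the γ-hydrogens of 8 in place.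

**8 ⇒ 4 + 5 (through 7 and 6).** The C=C bonds of the two nitrovinyl arms are cut, giving 4 and two equivalents of 5. This uses the simplest one-carbon nitro building block and places the activating group exactly where the cycloaddition needs it. The ring carbon that later carries the aryl group is α to the formyl group in 4 and γ to the nitro group in 8. The forward addition and elimination must therefore use only weak, catalytic or hindered base in the cold, so that this carbon is not epimerised and the double bond of 8 stays in conjugation.

**4 ⇒ 3 ⇒ 2.** The formyl groups of 4 are traced through the thioesters of 3 to the free acids of 2. The two acids must be told apart from the two esters and lowered by exactly one oxidation level. A route through the primary alcohols is excluded because each would lactonise onto its cis ester. The demand is a neutral, chemoselective reduction that stops at the aldehyde.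

**2 ⇒ 1.** The two ester C–O bonds of 2 are cut and the anhydride bridges restored, giving 1. All four stereocenters of the target are thereby traced to a purchased compound. The opening of the two bridges by an alcohol cannot be regioselective, so the forward step has to deliver the head-to-tail isomer free of the head-to-head one by crystallisation.

## Other disconnections considered

Alternative 1: The cut is a single ring bond of the cyclobutane, between an aryl-bearing carbon and the neighbouring carbon that carries the oxygenated one-carbon arm.
- *Forward key step.* The open-chain (E)-styrenyl secondary mesylate A2 (racemic, (2R*,3S*)) would be treated with a diboron reagent, an alkoxide and a CuCl–diphosphine catalyst. A boryl complex of monovalent copper adds syn across the styrenyl double bond, boron to the distal carbon and copper to the benzylic carbon. The benzylic C–Cu bond then displaces the mesylate with inversion and closes the ring to the cyclobutylboronate A1.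
- *In its favour.* Both veratryl rings enter intact. The closure is stereospecific twice over: the syn addition to the (E)-alkene fixes the cis aryl/boron pair, and the inversion at the mesylate carbon turns the relative configuration of A2 into the cis relation between the CH2O arm and its neighbouring aryl group. Attack on the other alkene face would lead to an all-cis ring and should be sterically penalised.
- *Against it here.* A2 already holds two adjacent acyclic stereocenters that need their own stereoselective chemistry. After the closure, boron must be exchanged for a carboxyl carbon with retention (homologation, then oxidation), and the silyl ether must be removed and oxidised, before either imide can be made. A1 has no symmetry, so no operation can be done twofold.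
- *Comparison.* On structure A1 is better than the chosen plan in one respect: no arene has to be constructed. On mechanism the two key steps are equal, each being stereochemically well defined. The chosen plan inherits all four ring centers where this one has to create them, and the step count would be clearly higher (estimated at twelve or more against eight).

Alternative 2: The cut is both imide C–N bonds, made at the very beginning.
- *Forward key step.* Two equivalents of 16 would open the two anhydride rings of 1, one carbonyl each on 1,3-related ring carbons, to give the bis-imide diacid A3.
- *In its favour.* The stereochemistry is the same purchased arrangement as in the chosen plan (equal). The imides form from a ready-activated acyl donor with no acid chloride and no protecting group (better).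
- *Against it here.* The opening is as unselective between head-to-tail and head-to-head as step 1 of the chosen plan (equal). The two free carboxyl groups of A3 must then be replaced by aryl groups, which means a decarboxylative arylation through a planar cyclobutyl radical. The configuration at those two carbons would no longer be inherited and would have to be re-established by steric preference. That chemistry would also run in the presence of two conjugated N-acyl lactams, which accept radicals and nucleophiles and donate their acyl group.
- *Comparison.* On step economy this alternative is better on paper (three or four steps). On mechanism and functional-group tolerance it is weaker: the most fragile function is made first and the stereochemical information at two centers is given up.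

Alternative 3: The cut is two opposite ring bonds of the cyclobutane, the retron of a [2+2] photodimerisation.
- *Forward key step.* Two molecules of 6,7-dimethoxycoumarin A5 would be united under triplet sensitisation by a diaryl ketone to the anti head-to-tail dimer A4, forming the C3–C4' and C4–C3' bonds.
- *In its favour.* One step makes ring A and all four stereocenters from a flat, inexpensive compound. Both arenes and both carboxyl carbons are present. The lactone bridges tie each aryl group cis to one carbonyl, and the anti head-to-tail union gives the trans relations, so A4 maps onto the target exactly.
- *Against it here.* Head-to-head versus head-to-tail and syn versus anti are decided in a triplet 1,4-biradical, and for coumarins sensitised dimerisation is generally expected to favour head-to-head union, so the required isomer may be a minor one. Each lactone must then be opened and the freed phenolic oxygen removed (sulfonylation, then reduction with a palladium catalyst and a hydride source), two operations per ring that add nothing to the skeleton. The free phenol ester would also tend to close back to the lactone.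
- *Comparison.* It is better in that no arene has to be built, and roughly equal in step count (about seven against eight). It is also equal in using a sacrificial heteroatom (an oxygen excised there, a nitro group here). The chosen plan is stronger on structure, because the ring-forming event needs no regio- or stereoselectivity at all.

Key step: step 5

## Route

**Step 1**
Reactants: 1 cis,trans,cis-cyclobutane-1,2,3,4-tetracarboxylic 1,2:3,4-dianhydride
Product: 2 (1α,2α,3β,4β)-2,4-bis(methoxycarbonyl)cyclobutane-1,3-dicarboxylic acid
Conditions: MeOH, reflux; evaporate; crystallise from EtOAc
Reagents that add atoms: methanol, CO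
Why: Alcoholysis of a cyclic anhydride: each bridge is opened once at either carbonyl, so the head-to-tail diester 2 and its head-to-head isomer should form in comparable amounts, and the centrosymmetric 2 is expected to be the less soluble and to crystallise. No ring C–H bond is touched, so the cis,trans,cis arrangement of 1 is carried over unchanged.

**Step 2**
Reactants: 2 (1α,2α,3β,4β)-2,4-bis(methoxycarbonyl)cyclobutane-1,3-dicarboxylic acid
Product: 3 dimethyl (1α,2α,3β,4β)-2,4-bis[(ethylsulfanyl)carbonyl]cyclobutane-1,3-dicarboxylate
Conditions: EtSH (3 equiv), EDC·HCl (2.4 equiv), DMAP (0.1 equiv), CH2Cl2/THF, 0 °C → rt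
Reagents that add atoms: ethanethiol, CCS
Why: Carbodiimide-mediated (Steglich-type) thioesterification; the soft thiol traps the activated acyl group faster than it can enolise and the methyl esters are inert. The two acids are trans across the ring and each has only an ester as cis neighbour, so no anhydride can re-form.

**Step 3**
Reactants: 3 dimethyl (1α,2α,3β,4β)-2,4-bis[(ethylsulfanyl)carbonyl]cyclobutane-1,3-dicarboxylate
Product: 4 dimethyl (1α,2α,3β,4β)-2,4-diformylcyclobutane-1,3-dicarboxylate
Conditions: Et3SiH (6 equiv), 10% Pd/C (10 mol% Pd), acetone, rt
Reagents that add atoms: none
Why: Fukuyama reduction: zerovalent palladium inserts into the C–S bond, the silane delivers hydride and reductive elimination releases the aldehyde under neutral conditions, leaving the methyl esters and the α-stereocenters untouched. Stopping at the aldehyde avoids the alcohol stage, which would lactonise onto the cis ester.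

**Step 4**
Reactants: 4 dimethyl (1α,2α,3β,4β)-2,4-diformylcyclobutane-1,3-dicarboxylate; 5 nitromethane
Product: 8 dimethyl (1α,2α,3β,4β)-2,4-bis[(E)-2-nitroethenyl]cyclobutane-1,3-dicarboxylate, via bis(nitro alcohol) 6 (not isolated), via bis(mesylate) 7 (not isolated)
Conditions: 5 (10 equiv), Et3N (0.2 equiv), THF, 0 °C → rt; AcOH, concentrate; then MsCl (2.4 equiv), iPr2NEt (5 equiv), CH2Cl2, −20 → 0 °C
Reagents that add atoms: none
Why: Twofold Henry (nitroaldol) addition under catalytic amine, then mesylation and E1cB loss of methanesulfonate give the conjugated (E)-nitroalkene, the thermodynamically preferred geometry; the carbinol centers of 6 and 7 are mixtures that disappear. The ring carbon α to the formyl group is the one epimerisable center and is not protected by thermodynamics, hence a weak catalytic base with excess nitromethane as proton source for the addition and a hindered amine in the cold for the elimination.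

**Step 5**
Reactants: 8 dimethyl (1α,2α,3β,4β)-2,4-bis[(E)-2-nitroethenyl]cyclobutane-1,3-dicarboxylate; 9 2,3-dimethoxybuta-1,3-diene
Product: 10 dimethyl (1α,2α,3β,4β)-2,4-bis(3,4-dimethoxy-6-nitrocyclohex-3-en-1-yl)cyclobutane-1,3-dicarboxylate (cyclohexene centers undefined)
Conditions: 9 (8 equiv), BHT (0.1 equiv), PhMe, 110 °C, sealed tube
Reagents that add atoms: none
Why: The electron-poor (E)-nitroalkene and the electron-rich 2,3-dialkoxydiene combine in a concerted, suprafacial, normal-electron-demand [4+2] cycloaddition under neutral thermal conditions, the closest known reaction type being the Diels–Alder reaction of nitroalkenes with 2,3-dioxygenated butadienes. Each cyclohexene ring closes in one intermolecular event in which the two diene termini bond to the two alkene carbons, so both σ-bonds of a ring form together, and the event runs once on each arm with one molecule of 9. Each ring gains two stereocenters whose trans relation follows from the E geometry of the dienophile by suprafacial addition, while their sense relative to ring A is uncontrolled; none needs control because all four are removed in step 6. No regioselectivity is required, since the diene is symmetric and the two arms are related by the inversion centre. What is required is periselectivity for the carbon diene over a hetero-[4+2] in which the nitroalkene would act as an O=N–C=C four-atom component toward one enol ether double bond; heat without any Lewis acid favours the all-carbon adduct. The four stereocenters of ring A take no part in bonding and no base is present, so the γ-hydrogens of 8 stay in place. Excess diene and the radical inhibitor suppress polymerisation, and acid is excluded to keep the bis(enol ether) of 10 intact.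

**Step 6**
Reactants: 10 dimethyl (1α,2α,3β,4β)-2,4-bis(3,4-dimethoxy-6-nitrocyclohex-3-en-1-yl)cyclobutane-1,3-dicarboxylate
Product: 12 dimethyl (1α,2α,3β,4β)-2,4-bis(3,4-dimethoxyphenyl)cyclobutane-1,3-dicarboxylate, via bis(nitrocyclohexadiene) 11 (not isolated)
Conditions: DDQ (2.1 equiv), CH2Cl2, 0 °C; filter; then DBU (3 equiv), 0 °C → rt
Reagents that add atoms: none
Why: DDQ removes hydride from an allylic CH2 of the electron-rich bis(enol ether) and proton loss from the other CH2 gives the 2,3-dimethoxy-1,3-diene 11 whichever CH2 is attacked first (quinone dehydrogenation of an enol ether). In 11 the nitro group is allylic and its departure leaves the arenium ion of the veratryl ring, so DBU-assisted loss of HNO2 is driven by aromatisation, places the methoxy groups meta and para to ring A and removes all transient cyclohexene centers. One equivalent of quinone per ring is used so that no oxidant remains to dehydrogenate 11 before nitrite has left.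

**Step 7**
Reactants: 12 dimethyl (1α,2α,3β,4β)-2,4-bis(3,4-dimethoxyphenyl)cyclobutane-1,3-dicarboxylate
Product: 13 (1α,2α,3β,4β)-2,4-bis(3,4-dimethoxyphenyl)cyclobutane-1,3-dicarboxylic acid
Conditions: LiOH·H2O (6 equiv), THF/H2O (3:1), rt; then 1 M HCl
Reagents that add atoms: lithium hydroxide, [Li+].[OH-]
Why: Saponification by acyl–oxygen cleavage: hydroxide adds to the ester carbonyl far faster than it removes the α-hydrogen, whose loss would also put an exocyclic sp2 center on the strained ring, and the carboxylate once formed is no longer enolisable under these conditions. The aryl methyl ethers are inert, and aqueous hydroxide at room temperature is used in place of an alkoxide so that the cis,trans,cis arrangement is kept under kinetic control.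

**Step 8**
Reactants: 13 (1α,2α,3β,4β)-2,4-bis(3,4-dimethoxyphenyl)cyclobutane-1,3-dicarboxylic acid; 14 5,6-dihydropyridin-2(1H)-one
Product: 17 1,1'-{[(1α,2α,3β,4β)-2,4-bis(3,4-dimethoxyphenyl)cyclobutane-1,3-diyl]dicarbonyl}bis(5,6-dihydropyridin-2(1H)-one), via diacid chloride 15 (not isolated), via lithium lactamate 16 (not isolated)
Conditions: 14 (3 equiv), LiN(SiMe3)2 (1 M in THF, 2.2 equiv), THF, −78 °C; separately oxalyl chloride (3 equiv), DMF (cat.), CH2Cl2, 0 °C → rt, evaporate; crude 15 in THF added to 16, −78 → −30 °C; aq. NH4Cl
Reagents that add atoms: none
Why: Acid chloride formation through the chloroiminium species from oxalyl chloride and DMF, then twofold N-acylation in which two molecules of the lithium amide 16 each displace one chloride of 15, the usual way to N-acyl-5,6-dihydropyridin-2(1H)-ones. At −78 °C the delocalised nitrogen anion is a good nucleophile and a weak base, and the surplus of neutral 14 ensures that no silylamide is left, so substitution at the acyl chloride should outrun ketene formation and α-deprotonation of the imide. The four ring centers therefore keep the configuration of 13.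

## Compound list

1 | cis,trans,cis-cyclobutane-1,2,3,4-tetracarboxylic 1,2:3,4-dianhydride (the two anhydride rings on opposite faces) | O=C4OC(=O)[C@H]1[C@H](C(=O)OC5=O)[C@H]5[C@H]14 | starting material
2 | (1α,2α,3β,4β)-2,4-bis(methoxycarbonyl)cyclobutane-1,3-dicarboxylic acid (centrosymmetric head-to-tail diester diacid) | OC(=O)[C@H]1[C@H](C(=O)OC)[C@H](C(O)=O)[C@H]1C(=O)OC | intermediate
3 | dimethyl (1α,2α,3β,4β)-2,4-bis[(ethylsulfanyl)carbonyl]cyclobutane-1,3-dicarboxylate | CCSC(=O)[C@H]1[C@H](C(=O)OC)[C@H](C(=O)SCC)[C@H]1C(=O)OC | intermediate
4 | dimethyl (1α,2α,3β,4β)-2,4-diformylcyclobutane-1,3-dicarboxylate | O=C[C@H]1[C@H](C(=O)OC)[C@H](C=O)[C@H]1C(=O)OC | intermediate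
5 | nitromethane | C[N+](=O)[O-] | starting material
6 | dimethyl (1α,2α,3β,4β)-2,4-bis(1-hydroxy-2-nitroethyl)cyclobutane-1,3-dicarboxylate (carbinol centers undefined) | [O-][N+](=O)CC(O)[C@H]1[C@H](C(=O)OC)[C@H](C(O)C[N+](=O)[O-])[C@H]1C(=O)OC | intermediate
7 | dimethyl (1α,2α,3β,4β)-2,4-bis[1-(methylsulfonyloxy)-2-nitroethyl]cyclobutane-1,3-dicarboxylate (side-chain centers undefined) | CS(=O)(=O)OC(C[N+](=O)[O-])[C@H]1[C@H](C(=O)OC)[C@H](C(C[N+](=O)[O-])OS(C)(=O)=O)[C@H]1C(=O)OC | intermediate
8 | dimethyl (1α,2α,3β,4β)-2,4-bis[(E)-2-nitroethenyl]cyclobutane-1,3-dicarboxylate (centrosymmetric) | [O-][N+](=O)/C=C/[C@H]1[C@H](C(=O)OC)[C@H](/C=C/[N+](=O)[O-])[C@H]1C(=O)OC | intermediate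
9 | 2,3-dimethoxybuta-1,3-diene | COC(=C)C(=C)OC | starting material
10 | dimethyl (1α,2α,3β,4β)-2,4-bis(3,4-dimethoxy-6-nitrocyclohex-3-en-1-yl)cyclobutane-1,3-dicarboxylate (cyclohexene centers undefined) | COC1=C(OC)CC([N+](=O)[O-])C(C1)[C@H]1[C@H](C(=O)OC)[C@H](C2CC(OC)=C(OC)CC2[N+](=O)[O-])[C@H]1C(=O)OC | intermediate
11 | dimethyl (1α,2α,3β,4β)-2,4-bis(3,4-dimethoxy-6-nitrocyclohexa-2,4-dien-1-yl)cyclobutane-1,3-dicarboxylate (cyclohexadiene centers undefined) | COC1=CC([N+](=O)[O-])C(C=C1OC)[C@H]1[C@H](C(=O)OC)[C@H](C2C=C(OC)C(OC)=CC2[N+](=O)[O-])[C@H]1C(=O)OC | intermediate
12 | dimethyl (1α,2α,3β,4β)-2,4-bis(3,4-dimethoxyphenyl)cyclobutane-1,3-dicarboxylate | COc1ccc([C@H]2[C@H](C(=O)OC)[C@H](c3ccc(OC)c(OC)c3)[C@H]2C(=O)OC)cc1OC | intermediate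
13 | (1α,2α,3β,4β)-2,4-bis(3,4-dimethoxyphenyl)cyclobutane-1,3-dicarboxylic acid | COc1ccc([C@H]2[C@H](C(=O)O)[C@H](c3ccc(OC)c(OC)c3)[C@H]2C(=O)O)cc1OC | intermediate
14 | 5,6-dihydropyridin-2(1H)-one | O=C1NCCC=C1 | starting material
15 | (1α,2α,3β,4β)-2,4-bis(3,4-dimethoxyphenyl)cyclobutane-1,3-dicarbonyl dichloride | COc1ccc([C@H]2[C@H](C(=O)Cl)[C@H](c3ccc(OC)c(OC)c3)[C@H]2C(=O)Cl)cc1OC | intermediate
16 | lithium salt of 5,6-dihydropyridin-2(1H)-one (N-lithio lactam) | [Li+].O=C1[N-]CCC=C1 | intermediate
17 | 1,1'-{[(1α,2α,3β,4β)-2,4-bis(3,4-dimethoxyphenyl)cyclobutane-1,3-diyl]dicarbonyl}bis(5,6-dihydropyridin-2(1H)-one), CNP0199212.1 | COc1ccc([C@H]2[C@H](C(=O)N3CCC=CC3=O)[C@H](c3ccc(OC)c(OC)c3)[C@H]2C(=O)N2CCC=CC2=O)cc1OC | target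

## Step count and least certain steps

Total step count: 8. Longest linear sequence: 8 steps (1 → 17); 5, 9 and 14 are purchased and enter directly.

**Step 5 (key step).** The most likely failure is a cycloaddition that is too slow for a β-alkyl nitroalkene of only moderate activation. Prolonged heating would then allow thermal decomposition or polymerisation of 8 and of the diene before both arms have reacted. A second possibility is diversion into the hetero-[4+2] manifold, giving cyclic nitronates, or drift of the double bond of 8 out of conjugation.

Fallback: the approach changes from building the arenes to attaching them. It sets out from 2 and returns at 12. Acid 2 would be converted with N-hydroxyphthalimide and a carbodiimide into dimethyl (1α,2α,3β,4β)-2,4-bis{[(1,3-dioxoisoindolin-2-yl)oxy]carbonyl}cyclobutane-1,3-dicarboxylate F1. This would be coupled with (3,4-dimethoxyphenyl)zinc chloride F2 (from commercial 4-bromo-1,2-dimethoxybenzene by magnesium insertion and transmetalation with ZnCl2) under NiCl2(dme) and 4,4'-di-tert-butyl-2,2'-bipyridine in THF/DMF at rt, a decarboxylative Negishi arylation. Each cyclobutyl radical should be captured on the face away from the substituent on the carbon across the ring, which is the configuration of 12. This is held in reserve because the configuration at the two aryl-bearing carbons would then rest on that steric preference instead of being inherited.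

**Step 6.** The most likely failure is over-oxidation: a second hydride abstraction from 11 before HNO2 has left would retain nitrogen as a nitroarene. The acidic hydroquinone might also cleave the enol ethers if moisture is present.

Fallback: nitrogen is removed before any oxidant is used. It sets out from 10 and returns at 12. Radical denitration of 10 with Bu3SnH and AIBN in PhMe at 110 °C would give dimethyl (1α,2α,3β,4β)-2,4-bis(3,4-dimethoxycyclohex-3-en-1-yl)cyclobutane-1,3-dicarboxylate F3. With no nitro group left, F3 can then be dehydrogenated to 12 with DDQ (two equivalents per ring) without any question of selectivity.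

**Step 4.** The most likely failure is loss of configuration at the ring carbon through enolisation of the aldehyde, together with reversal of the nitroaldol, while the amine catalyst is present. Closure of a nitro alcohol onto its cis ester during the addition is a further risk, to be met by a short reaction time, acidification and immediate mesylation. Deconjugation of the nitroalkene to the allylic nitro isomer during the elimination is a third.

Fallback: the C–C bond is made irreversibly at the acid oxidation level and the aldehyde is never formed. It sets out from 2 and returns at 6. Acid 2 would be activated with 1,1'-carbonyldiimidazole to dimethyl (1α,2α,3β,4β)-2,4-bis(1H-imidazole-1-carbonyl)cyclobutane-1,3-dicarboxylate F4. C-acylation of the potassium nitronate of 5 (from 5 and KOtBu in THF) would give dimethyl (1α,2α,3β,4β)-2,4-bis(2-nitroacetyl)cyclobutane-1,3-dicarboxylate F5, which is held as its unreactive nitronate until work-up. NaBH4 in MeOH at 0 °C would reduce F5 to 6, which is dehydrated as in step 4.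

**Step 8.** The most likely failure is proton transfer in place of acylation: ketene formation from 15 or α-deprotonation of the newly formed imide by the lithium amide, each with loss of configuration at C1 or C3. Incomplete second acylation and cleavage of the reactive imide during work-up are further risks.

Fallback: no metal amide is used. It sets out from 15 and returns at 17. Lactam 14 would be silylated (Me3SiCl, Et3N) to 1-(trimethylsilyl)-5,6-dihydropyridin-2(1H)-one F6. Two equivalents of F6 would be heated with 15 in PhMe, so that each N–Si bond is exchanged for an N–acyl bond under neutral conditions with loss of volatile chlorotrimethylsilane.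

**Step 1.** The most likely failure is an unfavourable partition between head-to-tail and head-to-head opening, combined with incomplete separation by crystallisation. Slow further esterification in hot methanol is a minor risk.

Fallback: the sulfur nucleophile is introduced first and the separation is moved to a neutral, chromatographable stage. It sets out from 1 and returns at 3. Thiolysis of 1 with EtSH, Et3N and catalytic DMAP would give (1α,2α,3β,4β)-2,4-bis[(ethylsulfanyl)carbonyl]cyclobutane-1,3-dicarboxylic acid F7 together with its regioisomer. Methylation of the mixture with trimethylsilyldiazomethane in PhMe/MeOH, then chromatography, would deliver 3.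

## Further compounds

F1 | step 5 | dimethyl (1α,2α,3β,4β)-2,4-bis{[(1,3-dioxoisoindolin-2-yl)oxy]carbonyl}cyclobutane-1,3-dicarboxylate | O=C(ON1C(=O)c2ccccc2C1=O)[C@H]1[C@H](C(=O)OC)[C@H](C(=O)ON2C(=O)c3ccccc3C2=O)[C@H]1C(=O)OC
F2 | step 5 | (3,4-dimethoxyphenyl)zinc chloride | COc1ccc([Zn]Cl)cc1OC
F3 | step 6 | dimethyl (1α,2α,3β,4β)-2,4-bis(3,4-dimethoxycyclohex-3-en-1-yl)cyclobutane-1,3-dicarboxylate (cyclohexene centers undefined) | COC1=C(OC)CC(CC1)[C@H]1[C@H](C(=O)OC)[C@H](C2CCC(OC)=C(OC)C2)[C@H]1C(=O)OC
F4 | step 4 | dimethyl (1α,2α,3β,4β)-2,4-bis(1H-imidazole-1-carbonyl)cyclobutane-1,3-dicarboxylate | O=C(n1ccnc1)[C@H]1[C@H](C(=O)OC)[C@H](C(=O)n2ccnc2)[C@H]1C(=O)OC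
F5 | step 4 | dimethyl (1α,2α,3β,4β)-2,4-bis(2-nitroacetyl)cyclobutane-1,3-dicarboxylate | [O-][N+](=O)CC(=O)[C@H]1[C@H](C(=O)OC)[C@H](C(=O)C[N+](=O)[O-])[C@H]1C(=O)OC
F6 | step 8 | 1-(trimethylsilyl)-5,6-dihydropyridin-2(1H)-one | C[Si](C)(C)N1CCC=CC1=O
F7 | step 1 | (1α,2α,3β,4β)-2,4-bis[(ethylsulfanyl)carbonyl]cyclobutane-1,3-dicarboxylic acid | CCSC(=O)[C@H]1[C@H](C(=O)O)[C@H](C(=O)SCC)[C@H]1C(=O)O
A1 | alternative 1 | pinacol [2,4-bis(3,4-dimethoxyphenyl)-3-(triisopropylsilyloxymethyl)cyclobutyl]boronate (racemic, relative configuration as drawn) | COc1ccc(cc1OC)[C@H]1[C@H](CO[Si](C(C)C)(C(C)C)C(C)C)[C@H](c2ccc(OC)c(OC)c2)[C@H]1B1OC(C)(C)C(C)(C)O1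
A2 | alternative 1 | (E)-(2R*,3S*)-3,5-bis(3,4-dimethoxyphenyl)-1-(triisopropylsilyloxy)pent-4-en-2-yl methanesulfonate (racemic) | CS(=O)(=O)O[C@@H](CO[Si](C(C)C)(C(C)C)C(C)C)[C@H](c1ccc(OC)c(OC)c1)/C=C/c1ccc(OC)c(OC)c1
A3 | alternative 2 | (1α,2α,3β,4β)-2,4-bis(2-oxo-5,6-dihydropyridine-1(2H)-carbonyl)cyclobutane-1,3-dicarboxylic acid | OC(=O)[C@H]1[C@H](C(=O)N2CCC=CC2=O)[C@H](C(O)=O)[C@H]1C(=O)N1CCC=CC1=O
A4 | alternative 3 | anti head-to-tail cyclodimer of 6,7-dimethoxycoumarin | O=C4Oc5cc(OC)c(OC)cc5[C@H]1[C@H](C(=O)Oc6cc(OC)c(OC)cc67)[C@H]7[C@H]14
A5 | alternative 3 | 6,7-dimethoxycoumarin | COc1cc2ccc(=O)oc2cc1OC
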